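**Assumption:** MeI, NBS and TIPSCl are counted as reagents, and [Fe(phen)3](SbF6)3 is a stock oxidant made beforehand from ferroin.

## Retrosynthetic overview

1. Target 16 ⇐ fluoride desilylation of bis-TIPS ether 15. The coumarate sits on the C2 oxymethyl from the start, and the free CH2OH on C3 comes from an aldehyde, so the two primary oxygens never need differentiating.
2. 15 ⇐ one organo-SOMO formal [4+2] of aldehyde 6 with cinnamyl ester 13: C2–C3 by addition of a chiral enamine radical cation to the styrene, then radical-to-cation crossover and Friedel–Crafts closure C1–C8a. All three stereocentres are set here.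
3. 13 ⇐ Mitsunobu esterification of allylic alcohol 9 with p-coumaric acid 12; 12 ⇐ Heck of 4-iodophenol with acrylic acid.
4. 6 and 9 ⇐ the same aryl bromide 4 (Heck with allyl alcohol; Heck with methyl acrylate, then DIBAL-H); 4 ⇐ catechol by methylation, para-bromination and silylation.
5. Ring order: both benzene rings are bought; the saturated six-membered ring of the tetralin is the only ring formed (step 9).

## Route

**Step 1**
Reactants: 1 catechol
Product: 2 guaiacol (2-methoxyphenol)
Conditions: MeI (0.8 equiv), K2CO3 (1.0 equiv), acetone, reflux; distil, recover catechol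
Reagents that add atoms: iodomethane, CI
Why: Williamson O-methylation of the catechol mono-anion, with the alkylating agent kept limiting so that the dimethyl ether stays minor and the mono-ether is separated by distillation.

**Step 2**
Reactants: 2 guaiacol
Product: 3 4-bromo-2-methoxyphenol
Conditions: NBS (1.0 equiv), MeCN, 0 °C → rt
Reagents that add atoms: N-bromosuccinimide, O=C1CCC(=O)N1Br
Why: Electrophilic aromatic bromination in which the free OH is the stronger director, so bromine enters para to OH and not para to OMe.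

**Step 3**
Reactants: 3 4-bromo-2-methoxyphenol
Product: 4 (4-bromo-2-methoxyphenoxy)triisopropylsilane
Conditions: TIPSCl (1.1 equiv), imidazole (2 equiv), DMF, rt
Reagents that add atoms: triisopropylsilyl chloride, CC(C)[Si](Cl)(C(C)C)C(C)C
Why: Silyl ether formation on the phenol; the TIPS group withstands Pd/base at 90–100 °C, DIBAL-H, Mitsunobu conditions, Fe(III) and borohydride, and leaves with fluoride at the end.

**Step 4**
Reactants: 4 (4-bromo-2-methoxyphenoxy)triisopropylsilane; 5 allyl alcohol
Product: 6 3-{3-methoxy-4-[(triisopropylsilyl)oxy]phenyl}propanal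
Conditions: Pd(OAc)2 (5 mol%), Bu4NCl (1 equiv), NaHCO3 (2.5 equiv), DMF, 90 °C
Reagents that add atoms: none
Why: Heck reaction of allyl alcohol under Jeffery conditions: aryl-Pd adds to the terminal carbon and β-hydride elimination toward the carbinol gives the enol, so the saturated aldehyde is delivered directly.

**Step 5**
Reactants: 4 (4-bromo-2-methoxyphenoxy)triisopropylsilane; 7 methyl acrylate
Product: 8 methyl (2E)-3-{3-methoxy-4-[(triisopropylsilyl)oxy]phenyl}prop-2-enoate
Conditions: Pd(OAc)2 (2 mol%), P(o-tol)3 (4 mol%), Et3N (1.5 equiv), DMF, 100 °C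
Reagents that add atoms: none
Why: Mizoroki–Heck arylation of the acrylate; syn-insertion followed by syn-β-hydride elimination gives only the E-cinnamate.

**Step 6**
Reactants: 8 methyl (2E)-3-{3-methoxy-4-[(triisopropylsilyl)oxy]phenyl}prop-2-enoate
Product: 9 (2E)-3-{3-methoxy-4-[(triisopropylsilyl)oxy]phenyl}prop-2-en-1-ol
Conditions: DIBAL-H (2.2 equiv), CH2Cl2, −78 → 0 °C; Rochelle salt work-up
Reagents that add atoms: none
Why: DIBAL-H 1,2-reduction of the conjugated ester to the allylic alcohol, leaving the E-alkene and the aryl silyl ether untouched.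

**Step 7**
Reactants: 10 4-iodophenol; 11 acrylic acid
Product: 12 (2E)-3-(4-hydroxyphenyl)prop-2-enoic acid (p-coumaric acid)
Conditions: Pd(OAc)2 (1 mol%), Et3N (3 equiv), MeCN, 80 °C; then 1 M HCl
Reagents that add atoms: none
Why: Ligand-free Heck reaction of an aryl iodide with acrylic acid (as its ammonium salt), which tolerates the free phenol and gives the E-acid.

**Step 8**
Reactants: 9 (2E)-3-{3-methoxy-4-[(triisopropylsilyl)oxy]phenyl}prop-2-en-1-ol; 12 p-coumaric acid
Product: 13 (2E)-3-{3-methoxy-4-[(triisopropylsilyl)oxy]phenyl}prop-2-en-1-yl (2E)-3-(4-hydroxyphenyl)prop-2-enoate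
Conditions: PPh3 (1.3 equiv), DIAD (1.3 equiv), 12 (1.2 equiv), THF, 0 °C → rt
Reagents that add atoms: none
Why: Mitsunobu esterification in which only the carboxylic acid (pKa about 4.5) protonates the betaine fast enough, so the primary allylic alkoxyphosphonium is displaced by carboxylate and not by the phenol (pKa about 9); both E-alkenes are untouched.

**Step 9**
Reactants: 6 3-{3-methoxy-4-[(triisopropylsilyl)oxy]phenyl}propanal (1.0 equiv); 13 cinnamyl coumarate (1.5 equiv, excess recovered)
Product: 15 [(1S,2R,3R)-3-(hydroxymethyl)-6-methoxy-1-{3-methoxy-4-[(triisopropylsilyl)oxy]phenyl}-7-[(triisopropylsilyl)oxy]-1,2,3,4-tetrahydronaphthalen-2-yl]methyl (2E)-3-(4-hydroxyphenyl)prop-2-enoate, via tetralin aldehyde 14 (not isolated)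
Conditions: (2S,5S)-5-benzyl-2-tert-butyl-3-methylimidazolidin-4-one·TFA (20 mol%), [Fe(phen)3](SbF6)3 (2.5 equiv), Na2HPO4 (2.5 equiv), H2O (2 equiv), DME, −30 °C, 24 h; then MeOH, NaBH4 (5 equiv), −30 → 0 °C
Reagents that add atoms: none
Why: Proposed new method: the E-enamine of 6 is oxidised by the outer-sphere Fe(III) oxidant to a 3π-electron radical cation whose Re face is shielded by the catalyst benzyl group, so its Si face adds to the β-carbon of the electron-rich E-styrene 13 (C3 = R; an open transition state with the aryl-bearing alkene carbon anti to the iminium arm and the alkene H, not CH2O-acyl, in the crowded inside position gives C2 = R), the benzylic radical is oxidised to the p-silyloxybenzyl cation and trapped by the tethered arene para to OMe through a chair with the aryl group equatorial (C1 = S, all-trans), and borohydride then reduces the epimerisable aldehyde 14 in the same flask without touching the cinnamate; the closest known reaction is the organo-SOMO formal [4+2] cycloaddition of 3-arylpropanals with styrenes (radical–polar crossover), extended here to a 1,2-disubstituted cinnamyl ester.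

**Step 10**
Reactants: 15 bis-TIPS tetralin alcohol
Product: 16 [(1S,2R,3R)-7-hydroxy-1-(4-hydroxy-3-methoxyphenyl)-3-(hydroxymethyl)-6-methoxy-1,2,3,4-tetrahydronaphthalen-2-yl]methyl (2E)-3-(4-hydroxyphenyl)prop-2-enoate (target)
Conditions: TBAF (2.4 equiv), AcOH (2.4 equiv), THF, 0 °C
Reagents that add atoms: none
Why: Fluoride desilylation of the two aryl silyl ethers, buffered with acetic acid so the phenoxides are protonated at once and neither ester cleavage nor acyl migration to the neighbouring CH2OH occurs; no stereocentre is touched.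

## Compound list

1 | catechol (benzene-1,2-diol) | Oc1ccccc1O | starting material
2 | guaiacol (2-methoxyphenol) | COc1ccccc1O | intermediate
3 | 4-bromo-2-methoxyphenol | COc1cc(Br)ccc1O | intermediate
4 | (4-bromo-2-methoxyphenoxy)triisopropylsilane | COc1cc(Br)ccc1O[Si](C(C)C)(C(C)C)C(C)C | intermediate
5 | allyl alcohol (prop-2-en-1-ol) | C=CCO | starting material
6 | 3-{3-methoxy-4-[(triisopropylsilyl)oxy]phenyl}propanal | COc1cc(CCC=O)ccc1O[Si](C(C)C)(C(C)C)C(C)C | intermediate
7 | methyl acrylate | C=CC(=O)OC | starting material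
8 | methyl (2E)-3-{3-methoxy-4-[(triisopropylsilyl)oxy]phenyl}prop-2-enoate | COC(=O)/C=C/c1ccc(O[Si](C(C)C)(C(C)C)C(C)C)c(OC)c1 | intermediate
9 | (2E)-3-{3-methoxy-4-[(triisopropylsilyl)oxy]phenyl}prop-2-en-1-ol | OC/C=C/c1ccc(O[Si](C(C)C)(C(C)C)C(C)C)c(OC)c1 | intermediate
10 | 4-iodophenol | Oc1ccc(I)cc1 | starting material
11 | acrylic acid | C=CC(=O)O | starting material
12 | (2E)-3-(4-hydroxyphenyl)prop-2-enoic acid (p-coumaric acid) | OC(=O)/C=C/c1ccc(O)cc1 | intermediate
13 | (2E)-3-{3-methoxy-4-[(triisopropylsilyl)oxy]phenyl}prop-2-en-1-yl (2E)-3-(4-hydroxyphenyl)prop-2-enoate | COc1cc(/C=C/COC(=O)/C=C/c2ccc(O)cc2)ccc1O[Si](C(C)C)(C(C)C)C(C)C | intermediate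
14 | [(1S,2R,3R)-3-formyl-6-methoxy-1-{3-methoxy-4-[(triisopropylsilyl)oxy]phenyl}-7-[(triisopropylsilyl)oxy]-1,2,3,4-tetrahydronaphthalen-2-yl]methyl (2E)-3-(4-hydroxyphenyl)prop-2-enoate | COc1cc([C@H]2c3cc(O[Si](C(C)C)(C(C)C)C(C)C)c(OC)cc3C[C@@H](C=O)[C@@H]2COC(=O)/C=C/c2ccc(O)cc2)ccc1O[Si](C(C)C)(C(C)C)C(C)C | intermediate
15 | [(1S,2R,3R)-3-(hydroxymethyl)-6-methoxy-1-{3-methoxy-4-[(triisopropylsilyl)oxy]phenyl}-7-[(triisopropylsilyl)oxy]-1,2,3,4-tetrahydronaphthalen-2-yl]methyl (2E)-3-(4-hydroxyphenyl)prop-2-enoate | COc1cc([C@H]2c3cc(O[Si](C(C)C)(C(C)C)C(C)C)c(OC)cc3C[C@@H](CO)[C@@H]2COC(=O)/C=C/c2ccc(O)cc2)ccc1O[Si](C(C)C)(C(C)C)C(C)C | intermediate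
16 | [(1S,2R,3R)-7-hydroxy-1-(4-hydroxy-3-methoxyphenyl)-3-(hydroxymethyl)-6-methoxy-1,2,3,4-tetrahydronaphthalen-2-yl]methyl (2E)-3-(4-hydroxyphenyl)prop-2-enoate | COc1cc([C@H]2c3cc(O)c(OC)cc3C[C@@H](CO)[C@@H]2COC(=O)/C=C/c2ccc(O)cc2)ccc1O | target

## Step count and risks

Total steps: 10. Longest linear sequence: 8 (steps 1, 2, 3, 5, 6, 8, 9, 10).

**Most likely to fail, in order:**

**Step 9 (SOMO [4+2] cascade).**
- The radical cation must add to a hindered 1,2-disubstituted alkene.
- The C2/C3 selectivity rests on an acyclic transition state and is the least secure prediction; it cannot be repaired by epimerisation, so minor diastereomers are removed by chromatography of 15.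
- The benzylic cation may be intercepted by water or the neighbouring ester before the arene closes the ring.
- Fallback, setting out from 6 and 13 and returning at 15: run the radical step deliberately as a carbo-hydroxylation (same catalyst and oxidant, wet DME with 10 equiv H2O, borohydride quench). This gives the open-chain diol (2R,3R)-2-[hydroxy(3-methoxy-4-triisopropylsilyloxyphenyl)methyl]-3-(hydroxymethyl)-4-(3-methoxy-4-triisopropylsilyloxyphenyl)butyl (2E)-3-(4-hydroxyphenyl)prop-2-enoate F1, whose carbinol centre is an irrelevant mixture. The ring is then closed in a separate step with TFA in CH2Cl2 at −20 °C. The p-silyloxybenzyl alcohol ionises reversibly, any tetrahydrofuran formed by the free CH2OH reopens, and the irreversible Friedel–Crafts alkylation para to OMe gives 15 with the aryl group equatorial. This is the lariciresinol-to-isolariciresinol type of closure and separates radical C–C bond formation from ring formation.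

**Step 8 (Mitsunobu with an unprotected phenol).**
- Phenol O-alkylation or ionisation of the cinnamyl alkoxyphosphonium could lower the yield.
- Fallback, setting out from 12 (with 9) and returning at 13: acetylate 12 with Ac2O/pyridine to (2E)-3-(4-acetoxyphenyl)prop-2-enoic acid F2. Couple F2 with 9 using EDC·HCl/DMAP in CH2Cl2 to give (2E)-3-{3-methoxy-4-[(triisopropylsilyl)oxy]phenyl}prop-2-en-1-yl (2E)-3-(4-acetoxyphenyl)prop-2-enoate F3. Cleave only the aryl acetate with pyrrolidine (1.2 equiv, CH2Cl2, 0 °C) to give 13.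

**Step 4 (Heck of an electron-rich aryl bromide with allyl alcohol).**
- Slow oxidative addition, branched or cinnamyl-alcohol by-products and aldehyde condensation are possible.
- Fallback, setting out from 8 and returning at 6: hydrogenate the alkene of 8 (H2, Pd/C, EtOAc) to methyl 3-{3-methoxy-4-[(triisopropylsilyl)oxy]phenyl}propanoate F4, then half-reduce with DIBAL-H (1.05 equiv, toluene, −78 °C) to aldehyde 6.

## Further compounds

F1 | step 9 | (2R,3R)-2-[hydroxy(3-methoxy-4-triisopropylsilyloxyphenyl)methyl]-3-(hydroxymethyl)-4-(3-methoxy-4-triisopropylsilyloxyphenyl)butyl (2E)-3-(4-hydroxyphenyl)prop-2-enoate | COc1cc(C[C@@H](CO)[C@@H](C(O)c2ccc(O[Si](C(C)C)(C(C)C)C(C)C)c(OC)c2)COC(=O)/C=C/c2ccc(O)cc2)ccc1O[Si](C(C)C)(C(C)C)C(C)C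
F2 | step 8 | (2E)-3-(4-acetoxyphenyl)prop-2-enoic acid | CC(=O)Oc1ccc(/C=C/C(=O)O)cc1
F3 | step 8 | (2E)-3-{3-methoxy-4-[(triisopropylsilyl)oxy]phenyl}prop-2-en-1-yl (2E)-3-(4-acetoxyphenyl)prop-2-enoate | COc1cc(/C=C/COC(=O)/C=C/c2ccc(OC(C)=O)cc2)ccc1O[Si](C(C)C)(C(C)C)C(C)C
F4 | step 4 | methyl 3-{3-methoxy-4-[(triisopropylsilyl)oxy]phenyl}propanoate | COC(=O)CCc1ccc(O[Si](C(C)C)(C(C)C)C(C)C)c(OC)c1
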